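The easy step comes first: a dissolved molecule of starting material has two ways out, so ask for its chances at that fork.

    starting material + free catalyst ⇌ catalyst intermediate (K1 = 0.24 M⁻¹, k1 = 150 M⁻¹ s⁻¹)
    catalyst intermediate → free catalyst + target (k2 = 0.63 s⁻¹)
    solid substrate ⇌ starting material, rate k3*(cs3 - [starting material]) while solid is left; crystals form when [starting material] > cs3 (cs3 = 0.36 M, k3 = 0.038 s⁻¹)
    starting material + protic impurity → quenched substrate (k4 = 0.015 M⁻¹ s⁻¹)

solid substrate 2.0 M; protic impurity 2.00 M; free catalyst 40 mM; time 4.0 min

- solid, in amounts per volume of the solution: solid substrate
- at the start none of the solid substrate is in solution
- starting material means what is dissolved; the solid is not counted in it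
- run time (flask): 4.0 min

1. how much target there is at 4.0 min, in percent of the solid substrate charged
2. concentration of starting material in solution at 4.0 min, in percent of saturation

The first step runs back at 625 s⁻¹, far faster than the second step goes on, so it stands as a pre-equilibrium. The catalytic exit is then pseudo-first-order in starting material, with constant 0.00605 s⁻¹. But the quench at the charged protic impurity has 0.0300 s⁻¹, which is faster. So a dissolved molecule becomes target with a chance of 16.8%: this catalytic constant over the sum of both exit constants is the fork share, or selectivity.

Dissolution against both exits sets a level of 0.185 M, approached with a time constant of 13.5 s, which is short against the run. That level is 51.3% of saturation. It feeds 1.60 M through the fork, less than the solid charged, so this reckoning commits to 13.4% target, with the impurity held at its charge.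

The forecast gives 13.7% and 64.5%, with the level “drifting from about 0.19 to 0.23 M as the impurity is used up to roughly half”. Its yield lies close to this reckoning, but its saturation lies higher.

The flask gives 13.5% and 63.8%. Protic impurity stands at 50% of its charge at 4.00 min, where the fork share is 28.9%. Target over target plus quenched substrate comes to 21.1%, between the two shares.

With 0.010 M of free catalyst, the fork share in the neighbour flask runs from 4.80% at the charged impurity to 9.65% at the 47% left. That neighbour flask gives 3.60% target, and target over target plus quenched substrate is 6.37%.

(Its constants were chosen freely; the flask was simulated.)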